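**Retrosynthetic overview**

- Numbering: chromone ring C has O1, C2, C3, C4; ring A is its benzo ring; ring B is the benzofuran benzene ring, C1' being bonded to C3. The strategy rests on ring B: the furan oxygen on C2' and the free hydroxyl on C5' sit para to each other, and C1' is para to the chromene oxygen on C4'. This is the pattern of a hydroquinone that a carbon nucleophile has entered, so ring B is traced back to a 1,4-benzoquinone.
- Key disconnection: the furan ring is cut at C3–C1' and at C2–O(C2'). This gives a 5-hydroxy-2-morpholinochromone carrying the chroman (rings A and C, morpholine as leaving group on C2) and 2,2-dimethyl-2H-chromene-5,8-dione (ring B as quinone).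
- Nucleophilic half: ring A is bought; ring C closes by cyclodehydration of a β-ketoamide made through a carbamoyl Baker–Venkataraman shift; the pyran is annulated at C7–C8 by propargyl Claisen/electrocyclisation and hydrogenated to the chroman.
- Electrophilic half: the chromene is annulated on 2,5-dimethoxyphenol by the same cascade and the arene is oxidised to the quinone. The furan ring closes last, as the halves are joined.

Key step: step 13

Remark: the Claisen cascade of step 7 is assumed to close mainly at C8, the usual outcome for 5-hydroxy-7-propargyloxychromones whose 5-OH is left chelated.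

**Route**

Step 1
Reactants: 1 2,4,6-trihydroxyacetophenone
Product: 2 1-[2,4-bis(benzyloxy)-6-hydroxyphenyl]ethan-1-one
Conditions: BnBr (2.1 equiv), K2CO3, DMF, rt
Reagents that add atoms: benzyl bromide, BrCc1ccccc1
Why: Williamson O-benzylation should stop at the bis-ether because the last hydroxyl is locked in a strong hydrogen bond to the acetyl carbonyl and is the least nucleophilic of the three.

Step 2
Reactants: 2 1-[2,4-bis(benzyloxy)-6-hydroxyphenyl]ethan-1-one; 3 morpholine-4-carbonyl chloride
Product: 4 2-acetyl-3,5-bis(benzyloxy)phenyl morpholine-4-carboxylate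
Conditions: NaH (1.1 equiv), THF, 0 °C to rt
Reagents that add atoms: none
Why: O-carbamoylation of the sodium phenoxide (NaH breaks the chelate) by the carbamoyl chloride is a standard acyl substitution, and at room temperature the carbamate does not yet migrate.

Step 3
Reactants: 4 2-acetyl-3,5-bis(benzyloxy)phenyl morpholine-4-carboxylate
Product: 5 1-[2,4-bis(benzyloxy)-6-hydroxyphenyl]-3-(morpholin-4-yl)propane-1,3-dione
Conditions: NaH (2.5 equiv), THF, reflux; then cold 1 M HCl to pH 5
Reagents that add atoms: none
Why: Carbamoyl Baker–Venkataraman rearrangement, in which the methyl ketone enolate attacks the neighbouring carbamate carbonyl through a six-membered transition state and the O-to-C shift is driven by the doubly stabilised β-ketoamide enolate/phenoxide, the brief cold quench avoiding lactonisation to a 4-hydroxycoumarin.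

Step 4
Reactants: 5 1-[2,4-bis(benzyloxy)-6-hydroxyphenyl]-3-(morpholin-4-yl)propane-1,3-dione
Product: 6 5,7-bis(benzyloxy)-2-(morpholin-4-yl)-4H-chromen-4-one
Conditions: Tf2O (1.5 equiv), CH2Cl2, 0 °C to rt; then MeOH, aq. NaHCO3
Reagents that add atoms: none
Why: Cyclodehydration by amide O-activation, a known route from 3-amino-1-(2-hydroxyaryl)propane-1,3-diones to 2-aminochromones: O-triflation gives an iminium triflate, the phenol adds to it, and loss of triflate and of the C3 proton closes ring C.

Step 5
Reactants: 6 5,7-bis(benzyloxy)-2-(morpholin-4-yl)-4H-chromen-4-one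
Product: 7 5,7-dihydroxy-2-(morpholin-4-yl)-4H-chromen-4-one
Conditions: H2 (1 atm), 10% Pd/C, THF/MeOH, rt
Reagents that add atoms: none
Why: Catalytic hydrogenolysis cleaves both benzylic C–O bonds while the C2=C3 bond, a push–pull vinylogous carbamate, is not reduced.

Step 6
Reactants: 7 5,7-dihydroxy-2-(morpholin-4-yl)-4H-chromen-4-one; 8 3-chloro-3-methylbut-1-yne
Product: 9 5-hydroxy-7-[(2-methylbut-3-yn-2-yl)oxy]-2-(morpholin-4-yl)-4H-chromen-4-one
Conditions: 8 (1.5 equiv), K2CO3, KI, CuI (5 mol %), DMF, 60 °C
Reagents that add atoms: none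
Why: Copper-assisted Williamson-type O-alkylation with the tertiary propargylic chloride should take place only at the free, more acidic 7-OH, since the 5-OH is hydrogen bonded to the C4 carbonyl.

Step 7
Reactants: 9 5-hydroxy-7-[(2-methylbut-3-yn-2-yl)oxy]-2-(morpholin-4-yl)-4H-chromen-4-one
Product: 11 5-hydroxy-8,8-dimethyl-2-(morpholin-4-yl)-8H-pyrano[2,3-f]chromen-4-one, via allenylphenol 10 (not isolated)
Conditions: N,N-diethylaniline, 190 °C, Ar
Reagents that add atoms: none
Why: Aromatic propargyl Claisen rearrangement to C8, enolisation to allenylphenol 10, 1,5-hydrogen shift and oxa-6π electrocyclisation should build the angular chromene, any minor linear isomer from attack at C6 being removed by chromatography.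

Step 8
Reactants: 11 5-hydroxy-8,8-dimethyl-2-(morpholin-4-yl)-8H-pyrano[2,3-f]chromen-4-one
Product: 12 5-hydroxy-8,8-dimethyl-2-(morpholin-4-yl)-9,10-dihydro-8H-pyrano[2,3-f]chromen-4-one
Conditions: H2 (1 atm), 10% Pd/C, EtOAc, rt
Reagents that add atoms: none
Why: Heterogeneous hydrogenation saturates the styrene-type chromene olefin, whereas the electron-rich C2=C3 enaminone bond and the arene are inert under one atmosphere of hydrogen.

Step 9
Reactants: 13 2,5-dimethoxybenzaldehyde
Product: 15 2,5-dimethoxyphenol, via 2,5-dimethoxyphenyl formate 14 (not isolated)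
Conditions: mCPBA, CH2Cl2, rt; then aq. NaOH, MeOH, rt; HCl
Reagents that add atoms: mCPBA (3-chloroperbenzoic acid), OOC(=O)c1cccc(Cl)c1
Why: Dakin-type Baeyer–Villiger oxidation, in which the electron-rich aryl group migrates in the Criegee intermediate to give formate 14, which is saponified in the same flask.

Step 10
Reactants: 15 2,5-dimethoxyphenol; 8 3-chloro-3-methylbut-1-yne
Product: 16 1,4-dimethoxy-2-[(2-methylbut-3-yn-2-yl)oxy]benzene
Conditions: 8 (2 equiv), K2CO3, KI, CuI (5 mol %), acetone, reflux
Reagents that add atoms: none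
Why: The same copper-assisted Williamson-type O-alkylation of a phenoxide by the tertiary propargylic chloride as in step 6, here on the only hydroxyl present.

Step 11
Reactants: 16 1,4-dimethoxy-2-[(2-methylbut-3-yn-2-yl)oxy]benzene
Product: 18 5,8-dimethoxy-2,2-dimethyl-2H-chromene, via allenylphenol 17 (not isolated)
Conditions: N,N-diethylaniline, 190 °C, Ar
Reagents that add atoms: none
Why: Propargyl Claisen rearrangement, 1,5-hydrogen shift of allenylphenol 17 and oxa-6π electrocyclisation give the chromene, and the regiochemistry is unambiguous because only one ortho position of the ether is free.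

Step 12
Reactants: 18 5,8-dimethoxy-2,2-dimethyl-2H-chromene
Product: 19 2,2-dimethyl-2H-chromene-5,8-dione
Conditions: (NH4)2Ce(NO3)6 (2.2 equiv), MeCN/H2O, 0 °C
Reagents that add atoms: water, O
Why: Oxidative demethylation of a hydroquinone dimethyl ether by two equivalents of tetravalent cerium, in which water adds at the two methoxy-bearing carbons of the oxidised arene and methanol is expelled, a fast reaction at 0 °C that should outrun attack on the chromene olefin.

Step 13
Reactants: 12 5-hydroxy-8,8-dimethyl-2-(morpholin-4-yl)-9,10-dihydro-8H-pyrano[2,3-f]chromen-4-one; 19 2,2-dimethyl-2H-chromene-5,8-dione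
Product: 21 Formosanatin D, via hydroquinone adduct 20 (not isolated)
Conditions: 19 (1.05 equiv, added slowly), Zn(OTf)2 (20 mol %), AcOH, 60 °C, Ar
Reagents that add atoms: none
Why: Proposed new method: C3 of 12 is the β-carbon of an enaminone that also draws electron density from O1, so it should add in conjugate fashion to C6 of the acid-activated quinone 19, and enolisation of the adduct gives the 3-aryl hydroquinone 20. Protonation of 20 at C3 unmasks a C2 iminium ion, the hydroxyl that came from the quinone C5 carbonyl (ortho to the new C–C bond) closes onto it in a 5-exo-trig mode, and loss of morpholine aromatises the furan ring, so the sequence is redox neutral and delivers the para hydroxyl free as the C5' OH. The closest known reactions are the Nenitzescu-type synthesis of 5-hydroxybenzofurans from tertiary enaminones and 1,4-benzoquinones and the formation of coumestans from 4-hydroxycoumarins and quinones; a 2-aminochromone has not been shown as the enaminone partner, and no stereocentre is formed. Attack must occur at quinone C6 and not C7, which the ring oxygen on C8a secures by turning the C5 carbonyl into a deactivated vinylogous ester so that the C8 carbonyl directs the nucleophile to C6. On the nucleophile the enaminone C3 should outcompete the chelated, acyl-deactivated C6 of ring A, and with C4 fixed as the ketone and the leaving group on C2 the closure can only give the coumaronochromone and not a coumestan. Slow addition of about one equivalent of 19 under argon limits oxidation of 20 by the quinone, and an aqueous Na2S2O4 wash followed by brief rewarming in AcOH would return any arylquinone to 20.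

**Compound list**

1 | 2,4,6-trihydroxyacetophenone | CC(=O)c1c(O)cc(O)cc1O | starting material
2 | 1-[2,4-bis(benzyloxy)-6-hydroxyphenyl]ethan-1-one | CC(=O)c1c(O)cc(OCc2ccccc2)cc1OCc1ccccc1 | intermediate
3 | morpholine-4-carbonyl chloride | O=C(Cl)N1CCOCC1 | starting material
4 | 2-acetyl-3,5-bis(benzyloxy)phenyl morpholine-4-carboxylate | CC(=O)c1c(OC(=O)N2CCOCC2)cc(OCc2ccccc2)cc1OCc1ccccc1 | intermediate
5 | 1-[2,4-bis(benzyloxy)-6-hydroxyphenyl]-3-(morpholin-4-yl)propane-1,3-dione | O=C(CC(=O)N1CCOCC1)c1c(O)cc(OCc2ccccc2)cc1OCc1ccccc1 | intermediate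
6 | 5,7-bis(benzyloxy)-2-(morpholin-4-yl)-4H-chromen-4-one | O=c1cc(N2CCOCC2)oc2cc(OCc3ccccc3)cc(OCc3ccccc3)c12 | intermediate
7 | 5,7-dihydroxy-2-(morpholin-4-yl)-4H-chromen-4-one | O=c1cc(N2CCOCC2)oc2cc(O)cc(O)c12 | intermediate
8 | 3-chloro-3-methylbut-1-yne | C#CC(C)(C)Cl | starting material
9 | 5-hydroxy-7-[(2-methylbut-3-yn-2-yl)oxy]-2-(morpholin-4-yl)-4H-chromen-4-one | C#CC(C)(C)Oc1cc(O)c2c(=O)cc(N3CCOCC3)oc2c1 | intermediate
10 | 5,7-dihydroxy-8-(3-methylbuta-1,2-dien-1-yl)-2-(morpholin-4-yl)-4H-chromen-4-one | CC(C)=C=Cc1c(O)cc(O)c2c(=O)cc(N3CCOCC3)oc12 | intermediate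
11 | 5-hydroxy-8,8-dimethyl-2-(morpholin-4-yl)-8H-pyrano[2,3-f]chromen-4-one | O=c1cc(N2CCOCC2)oc2c3C=CC(C)(C)Oc3cc(O)c12 | intermediate
12 | 5-hydroxy-8,8-dimethyl-2-(morpholin-4-yl)-9,10-dihydro-8H-pyrano[2,3-f]chromen-4-one | O=c1cc(N2CCOCC2)oc2c3CCC(C)(C)Oc3cc(O)c12 | intermediate
13 | 2,5-dimethoxybenzaldehyde | COc1ccc(OC)c(C=O)c1 | starting material
14 | 2,5-dimethoxyphenyl formate | COc1ccc(OC)c(OC=O)c1 | intermediate
15 | 2,5-dimethoxyphenol | COc1ccc(OC)c(O)c1 | intermediate
16 | 1,4-dimethoxy-2-[(2-methylbut-3-yn-2-yl)oxy]benzene | COc1ccc(OC)c(OC(C)(C)C#C)c1 | intermediate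
17 | 3,6-dimethoxy-2-(3-methylbuta-1,2-dien-1-yl)phenol | COc1ccc(OC)c(C=C=C(C)C)c1O | intermediate
18 | 5,8-dimethoxy-2,2-dimethyl-2H-chromene | COc1ccc(OC)c2c1OC(C)(C)C=C2 | intermediate
19 | 2,2-dimethyl-2H-chromene-5,8-dione | CC1(C)C=CC2=C(O1)C(=O)C=CC2=O | intermediate
20 | 3-(5,8-dihydroxy-2,2-dimethyl-2H-chromen-6-yl)-5-hydroxy-8,8-dimethyl-2-(morpholin-4-yl)-9,10-dihydro-8H-pyrano[2,3-f]chromen-4-one | O=c1c(-c4cc(O)c5OC(C)(C)C=Cc5c4O)c(N2CCOCC2)oc2c3CCC(C)(C)Oc3cc(O)c12 | intermediate
21 | Formosanatin D | CC1(C)C=Cc2c(c(O)cc3c2oc2oc4c5c(cc(O)c4c(=O)c23)OC(C)(C)CC5)O1 | target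

**Totals**

Total step count: 13. Longest linear sequence: 9 steps (steps 1 to 8, then step 13); the quinone half takes steps 9 to 12.

**Steps most likely to fail**

1. Step 13. The enaminone carbon may add too slowly, or at C7 of the quinone, and the adduct may be oxidised by unreacted quinone before it cyclises. The fallback uses known reactions only; it sets out from 12 and 18 and comes back at 20, which is then closed to 21. Compound 12 would be iodinated at C3 with N-iodosuccinimide (MeCN, 0 °C) to give 5-hydroxy-3-iodo-8,8-dimethyl-2-(morpholin-4-yl)-9,10-dihydro-8H-pyrano[2,3-f]chromen-4-one F1. In parallel, 18 would be brominated with N-bromosuccinimide (MeCN, 0 °C) at C6, the position ortho to the C5 methoxy group and para to the ring oxygen, to give 6-bromo-5,8-dimethoxy-2,2-dimethyl-2H-chromene F2. Bromine–lithium exchange (n-BuLi, THF, −78 °C) and trapping with 2-isopropoxy-4,4,5,5-tetramethyl-1,3,2-dioxaborolane would give 2-(5,8-dimethoxy-2,2-dimethyl-2H-chromen-6-yl)-4,4,5,5-tetramethyl-1,3,2-dioxaborolane F3. Suzuki–Miyaura coupling of F1 with F3 (Pd(OAc)2, SPhos, K3PO4, dioxane/H2O, 80 °C) would fix the C3–C1' bond with unambiguous regiochemistry and give 3-(5,8-dimethoxy-2,2-dimethyl-2H-chromen-6-yl)-5-hydroxy-8,8-dimethyl-2-(morpholin-4-yl)-9,10-dihydro-8H-pyrano[2,3-f]chromen-4-one F4. Oxidative demethylation with (NH4)2Ce(NO3)6 (MeCN/H2O, 0 °C) would give 6-[5-hydroxy-8,8-dimethyl-2-(morpholin-4-yl)-4-oxo-9,10-dihydro-4H,8H-pyrano[2,3-f]chromen-3-yl]-2,2-dimethyl-2H-chromene-5,8-dione F5. Reduction with aqueous Na2S2O4 would return hydroquinone 20, which on warming in AcOH should close to 21 with loss of morpholine. That closure is the intramolecular counterpart of the known acid-mediated exchange of the 2-amino group of 2-aminochromones by oxygen nucleophiles (their hydrolysis to 4-hydroxycoumarins).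

2. Step 12. The tetravalent cerium oxidant may attack the electron-rich chromene double bond or nitrate the ring, and the quinone may decompose or dimerise during isolation. The fallback sets out from 8 and commercial catechol and comes back at 19. Catechol would be mono-alkylated with 8 (K2CO3, KI, CuI, acetone, reflux) to give 2-[(2-methylbut-3-yn-2-yl)oxy]phenol F6. Thermal Claisen rearrangement and electrocyclisation (N,N-diethylaniline, 190 °C), possible only at the single free ortho position of the ether oxygen, would give 2,2-dimethyl-2H-chromen-8-ol F7. Teuber oxidation of this phenol, whose para position is free, with (KSO3)2NO in aqueous KH2PO4/acetone would give 19 directly. This replaces single-electron oxidation of a diether in acidic nitrate medium by oxidation of a free phenol near neutral pH.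

3. Step 3. Enolate formation may not be followed by acyl transfer, or the carbamate may be cleaved back to the phenol, because the carbamoyl carbonyl is a weak electrophile and the ketone is flanked by two ortho substituents. The fallback sets out from 2, bypasses 4 and 5, and comes back at 6. Compound 2 would be condensed with CS2 (KOtBu, toluene, rt) to give 5,7-bis(benzyloxy)-4-hydroxy-2H-chromene-2-thione F8. S-Alkylation with iodoethane (K2CO3, acetone) would give 5,7-bis(benzyloxy)-2-(ethylsulfanyl)-4H-chromen-4-one F9. Heating F9 with morpholine (ethylene glycol, 140 °C) would displace ethanethiol by addition–elimination at C2 and give 6, an established alternative entry to 2-morpholinochromones.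

**Further compounds**

F1 | step 13 | 5-hydroxy-3-iodo-8,8-dimethyl-2-(morpholin-4-yl)-9,10-dihydro-8H-pyrano[2,3-f]chromen-4-one | O=c1c(I)c(N2CCOCC2)oc2c3CCC(C)(C)Oc3cc(O)c12
F2 | step 13 | 6-bromo-5,8-dimethoxy-2,2-dimethyl-2H-chromene | COc1cc(Br)c(OC)c2c1OC(C)(C)C=C2
F3 | step 13 | 2-(5,8-dimethoxy-2,2-dimethyl-2H-chromen-6-yl)-4,4,5,5-tetramethyl-1,3,2-dioxaborolane | COc1cc(B2OC(C)(C)C(C)(C)O2)c(OC)c2c1OC(C)(C)C=C2
F4 | step 13 | 3-(5,8-dimethoxy-2,2-dimethyl-2H-chromen-6-yl)-5-hydroxy-8,8-dimethyl-2-(morpholin-4-yl)-9,10-dihydro-8H-pyrano[2,3-f]chromen-4-one | O=c1c(-c4cc(OC)c5OC(C)(C)C=Cc5c4OC)c(N2CCOCC2)oc2c3CCC(C)(C)Oc3cc(O)c12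
F5 | step 13 | 6-[5-hydroxy-8,8-dimethyl-2-(morpholin-4-yl)-4-oxo-9,10-dihydro-4H,8H-pyrano[2,3-f]chromen-3-yl]-2,2-dimethyl-2H-chromene-5,8-dione | O=c1c(C4=CC(=O)C5=C(C=CC(C)(C)O5)C4=O)c(N2CCOCC2)oc2c3CCC(C)(C)Oc3cc(O)c12
F6 | step 12 | 2-[(2-methylbut-3-yn-2-yl)oxy]phenol | C#CC(C)(C)Oc1ccccc1O
F7 | step 12 | 2,2-dimethyl-2H-chromen-8-ol | CC1(C)C=Cc2cccc(O)c2O1
F8 | step 3 | 5,7-bis(benzyloxy)-4-hydroxy-2H-chromene-2-thione | S=c1cc(O)c2c(OCc3ccccc3)cc(OCc3ccccc3)cc2o1
F9 | step 3 | 5,7-bis(benzyloxy)-2-(ethylsulfanyl)-4H-chromen-4-one | CCSc1cc(=O)c2c(OCc3ccccc3)cc(OCc3ccccc3)cc2o1
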